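Readings and results were generated by integration with made-up constants, and the scatter is random.

1. In this flask the added ligand, 19 mM, is charged below the free catalyst, 28 mM. The added ligand charged per free catalyst charged, the ligand equivalents 0.679, gives the fraction of the catalyst charge that added ligand can hold if it binds one to one.

the same everywhere: free catalyst 28 mM; added ligand 19 mM

| run | substrate | reagent | remark |
|---|---|---|---|
| zeta | 1.1 M | 0.58 M | run made earlier |
| delta | 1.1 M | 0.87 M | run made earlier |
| theta | 1.7 M | 1.16 M | run made earlier |
| flask | 1.1 M | 1.16 M |  |

| run | time / min | product / % | substrate / % |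
|---|---|---|---|
| zeta | 0.417 | 2 | 94 |
| zeta | 1.33 | 3 | 93 |
| zeta | 2.50 | 6 | 94 |
| zeta | 3.00 | 7 | 89 |
| zeta | 5.00 | 12 | 86 |
| zeta | 6.00 | 14 | 86 |
| zeta | 8.00 | 17 | 82 |
| delta | 0.667 | 7 | 94 |
| delta | 1.00 | 0 | 94 |
| delta | 1.33 | 2 | 94 |
| delta | 2.50 | 6 | 93 |
| delta | 3.00 | 8 | 91 |
| delta | 5.00 | 12 | 86 |
| delta | 8.00 | 16 | 78 |
| theta | 0.667 | 0 | 95 |
| theta | 2.00 | 4 | 96 |
| theta | 4.00 | 9 | 91 |
| theta | 6.00 | 18 | 86 |
| theta | 8.00 | 17 | 81 |

(readings scatter by 2 percentage points)

- factor on the rate of making product when 20% of the substrate are converted if reagent is charged twice over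
- factor on the rate when 20% of the substrate are converted if free catalyst is charged at 6.0 mM instead

- what was read earlier has a scatter of 2 percentage points, one standard deviation
- no earlier run changes the charge of free catalyst; that part of a forecast is a guess

2. The bench rule says that, with the other charges fixed, rate goes with the catalyst charge, first order. At 6.0 mM it gives a factor of 0.214.

3. That rule has a border. At 6.0 mM the ligand equivalents are 3.17, above one, so added ligand, if it binds one to one, suffices for the entire catalyst charge. The comparison is also made at 20% conversion and not at one clock time. The delta run holds 78% of its substrate at 8.00 min, and the bench rule stretches that time to about 37.3 min, which leaves the ligand longer to bind.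

4. My own reckoning therefore puts the catalyst factor below 0.214. For reagent it stays near one, since the zeta and delta runs read 17% and 16% product at 8.00 min, within the scatter of 2 percentage points.

5. The forecast gives 1.05 for reagent and 0.21 for catalyst, saying “Catalyst was never varied, so assuming first order”. On catalyst my reckoning differs from it by lying lower, without a number.

    free catalyst + added ligand ⇌ idle complex (K = 2900 /M, k = 0.0650 /M/s)
    catalyst intermediate A → catalyst intermediate B (k = 0.0850 /s)
    catalyst intermediate C → free catalyst + product (k = 0.580 /s)
    reagent + catalyst intermediate B ⇌ catalyst intermediate C (K = 1.20 /M, k = 0.0690 /M/s)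
    substrate + free catalyst ⇌ catalyst intermediate A (K = 4.00 /M, k = 0.0590 /M/s)

6. Doubled reagent gives 1.21, and 6.0 mM free catalyst gives 0.0621, less than the proportional 0.214. Ligand equivalents of 0.679 cap the idle complex, the off-cycle form, at 67.9% of the catalyst in this flask, and at 100 min it stands at 61.7%. In the 6.0 mM flask the equivalents are 3.17, so that cap lies above the catalyst charge, and its rate factor is 0.290 of the proportional one.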